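**Retrosynthetic overview**
- The target is the formal [4+2] homodimer of one vinylallenyl epoxy-ketone monomer; the central cyclohexene with its spiro carbon is made last from two molecules of that monomer, copying the presumed biosynthesis.
- In each cyclohexanone ring (C1 = C=O, C2 = C–prenyl, C3 = epoxide CH, C4 = CHOH, C5 = CH2, C6 = spiro/allene carbon) the three adjacent oxygenated carbons C1–C2–C3 are a masked dihydroxyacetone unit, and C4–C5–C6 is an enal at the aldehyde level.
- The ring is therefore a [3+3] adduct: a 1,3-dioxan-5-one (α,α′-dinucleophile) plus an enynal (1,3-dielectrophile), joined by Michael addition (C1–C6) and aldol closure (C3–C4).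
- C6 is sp2 in the monomer, so it can serve as a traceless relay stereocentre: iminium catalysis sets it, the bicyclic aldol passes its configuration to C1/C3/C4, and it is erased when the allene forms.
- Ring order: cyclohexanone ([3+3]) → oxirane (C2 carbinol from the dioxanone ketone, C3–O as leaving group) → central ring (dimerisation).

Key step: step 4

Assumption (chemistry): C6 of 8–19 and the allene axis of 20 are transient stereo-elements erased in the last step; 9–19 are drawn as the equatorial-alkynyl C6 series and 20 without an axial descriptor because the axis epimerises under the amine. Locants C1–C6 in the Why lines are the ring positions defined above, not nomenclature locants.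

**Route**

Step 1
Reactants: 1 2-methylbut-1-en-3-yne; 2 (E)-3-(dimethylamino)prop-2-enal
Product: 4 (E)-6-methylhepta-2,6-dien-4-ynal, via amino-dienynol lithium alkoxide 3 (not isolated)
Conditions: n-BuLi, THF, −78 °C; then 2, −78 → 0 °C; then 1 M HCl, 23 °C
Reagents that add atoms: water, O
Why: 1,2-addition of the lithium acetylide to the vinylogous formamide, then acid-induced loss of dimethylamine through the conjugated iminium ion (three-carbon enal homologation), should give the enynal with the thermodynamically preferred E geometry.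

Step 2
Reactants: 5 cis-2-phenyl-1,3-dioxan-5-ol
Product: 6 2-phenyl-1,3-dioxan-5-one
Conditions: DMP (1,1,1-triacetoxy-1,1-dihydro-1,2-benziodoxol-3(1H)-one), NaHCO3, CH2Cl2, 23 °C
Reagents that add atoms: none
Why: Buffered periodinane oxidation of a secondary alcohol leaves the benzylidene acetal intact; the ketone hydrates easily and is used directly.

Step 3
Reactants: 6 2-phenyl-1,3-dioxan-5-one
Product: 7 2-phenyl-5-(trimethylsilyloxy)-4H-1,3-dioxine (racemic)
Conditions: TMSOTf, Et3N, CH2Cl2, 0 °C
Reagents that add atoms: trimethylsilyl trifluoromethanesulfonate, C[Si](C)(C)OS(=O)(=O)C(F)(F)F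
Why: Soft enolisation and O-silylation of the symmetrical ketone gives the silyl enol ether (the latent C1 nucleophile) without any regiochemical question, since both α-carbons are equivalent.

Step 4
Reactants: 7 2-phenyl-5-(trimethylsilyloxy)-4H-1,3-dioxine; 4 (E)-6-methylhepta-2,6-dien-4-ynal
Product: 9 (1S,3R,5R,6S,8R)-6-hydroxy-8-(3-methylbut-3-en-1-ynyl)-3-phenyl-2,4-dioxabicyclo[3.3.1]nonan-9-one, via keto-aldehyde Michael adduct 8 (not isolated)
Conditions: (2R,5R)-5-benzyl-2-tert-butyl-3-methylimidazolidin-4-one·CF3CO2H (20 mol%), CH2Cl2–H2O, −40 °C; then pyrrolidine (30 mol%), AcOH (30 mol%), 23 °C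
Reagents that add atoms: none
Why: The iminium ion of enal 4 should accept silyl enol ether 7 at C6 (Mukaiyama–Michael, C1–C6 bond), and after hydrolysis to keto-aldehyde 8 pyrrolidinium acetate should close the carbocycle by a 6-(enolendo)-exo-trig aldol of the second α-carbon onto the aldehyde (C3–C4 bond). The closest known reactions are the organocatalytic Mukaiyama–Michael addition of silyl enol ethers to enals and the Stork-type α,α′-annulation of cyclic ketones with enals to bicyclo[3.3.1]nonan-9-ones. C6 is set by the catalyst, whose benzyl group shields one face of the E-iminium ion; C1 and C3 must be cis because the three-carbon bridge can only span the dioxanone diaxially, and under the reversible aldol/enolisation conditions they should settle with the alkynyl group on C6 equatorial, which relays the configuration of C6 to C1 and C3. The C4 hydroxyl should end axial (anti to O3, hydrogen-bonded to the bridging ketone) as the thermodynamic aldol, and the acid-labile acetal carbon should equilibrate to exo-phenyl. The step needs 1,4- rather than 1,2- or 1,6-addition, which the soft silyl enol ether and iminium activation of the β-carbon should secure, and the β-hydroxy ketone cannot dehydrate because C3 is a bridgehead (Bredt strain). Any C6-epimeric bicycle belongs to the antipodal series at C1/C3/C4 and should be removed by chromatography.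

Step 5
Reactants: 9 bicyclic aldol
Product: 10 6-O-tert-butyldimethylsilyl ether of 9
Conditions: TBSOTf, 2,6-lutidine, CH2Cl2, −78 → 0 °C
Reagents that add atoms: tert-butyldimethylsilyl trifluoromethanesulfonate, CC(C)(C)[Si](C)(C)OS(=O)(=O)C(F)(F)F
Why: Silylation under weakly basic conditions caps the axial C4 hydroxyl, which shuts off retro-aldol opening and later blocks the carbocycle face of the ketone.

Step 6
Reactants: 10 silyl ether
Product: 11 9-spiro-oxirane of 10 (oxirane oxygen on the carbocycle face syn to the C4 silyl ether; oxirane CH2 over the dioxane ring)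
Conditions: Me3S+ I−, KN(SiMe3)2, THF, −10 → 23 °C
Reagents that add atoms: trimethylsulfonium iodide, C[S+](C)C.[I-]
Why: Corey–Chaykovsky epoxidation of a ketone that cannot enolise (both α-carbons are bridgeheads); the sulfonium ylide should add irreversibly from the open dioxane face, anti to the axial C4 silyl ether, which sets C2 with carbon syn to O1/O3 and oxygen anti.

Step 7
Reactants: 11 spiro-oxirane
Product: 13 4-(tert-butyldimethylsilyloxy)-2-(3-methylbut-2-enyl)-6-(3-methylbut-3-en-1-ynyl)cyclohexane-1,2,3-triol (O1/O3 cis; O2/O4 trans to them), via benzylidene-protected tertiary alcohol 12 (not isolated)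
Conditions: Me2C=CHMgBr, CuI (20 mol%), THF, −30 → 0 °C; then AcOH–H2O–THF (3:1:1), 40 °C
Reagents that add atoms: 2-methylprop-1-enylmagnesium bromide, CC(C)=C[Mg]Br
Why: Copper-catalysed SN2 opening of the oxirane at its CH2 terminus by the isobutenyl organomagnesium reagent builds the linear prenyl group without allylic transposition, and aqueous acetic acid then hydrolyses the diaxially bridging benzylidene acetal while the hindered secondary TBS ether should survive.

Step 8
Reactants: 13 triol
Product: 14 1-O-triethylsilyl ether of 13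
Conditions: TESCl, imidazole, CH2Cl2, −40 °C
Reagents that add atoms: chlorotriethylsilane, CC[Si](Cl)(CC)CC
Why: The C3 hydroxyl is deactivated inductively by the C4 oxygen and flanked by the bulky TBS ether, and the tertiary C2 hydroxyl is inert to the silyl chloride, so kinetic monosilylation should favour C1–OH; any regioisomer should be separable by chromatography.

Step 9
Reactants: 14 mono-TES ether
Product: 16 2,3-epoxide bearing C1–OTES and C4–OTBS, via C3 mesylate 15 (not isolated)
Conditions: MsCl, Et3N, DMAP (cat.), CH2Cl2, 0 °C; then NaH, THF, 0 → 23 °C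
Reagents that add atoms: none
Why: Mesylation of the only free secondary hydroxyl, then 3-exo-tet displacement by the C2 alkoxide through the trans-diaxial conformer (Fürst–Plattner), inverts C3 and places the epoxide oxygen cis to the C4 oxygen and trans to the prenyl group.

Step 10
Reactants: 16 bis-silyl epoxide
Product: 17 epoxy alcohol with free C1–OH and C4–OTBS
Conditions: PPTS (cat.), MeOH, 0 °C
Reagents that add atoms: none
Why: Mild acid methanolysis removes a secondary TES ether much faster than a secondary TBS ether, and avoids the basic conditions that could trigger epoxide migration.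

Step 11
Reactants: 17 epoxy alcohol
Product: 18 (1S,3R,5S,6S)-5-(tert-butyldimethylsilyloxy)-1-(3-methylbut-2-enyl)-3-(3-methylbut-3-en-1-ynyl)-7-oxabicyclo[4.1.0]heptan-2-one
Conditions: DMP (1,1,1-triacetoxy-1,1-dihydro-1,2-benziodoxol-3(1H)-one), NaHCO3, CH2Cl2, 0 → 23 °C
Reagents that add atoms: none
Why: Buffered periodinane oxidation of the only free hydroxyl installs the C1 ketone last, so neither an α-ketol nor a base-sensitive α-alkynyl ketone is carried through earlier steps.

Step 12
Reactants: 18 silyl-protected α-alkynyl epoxy ketone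
Product: 19 (1S,3R,5S,6S)-5-hydroxy-1-(3-methylbut-2-enyl)-3-(3-methylbut-3-en-1-ynyl)-7-oxabicyclo[4.1.0]heptan-2-one
Conditions: HF·pyridine, pyridine, THF, 0 → 23 °C
Reagents that add atoms: none
Why: Buffered acidic fluoride cleaves the TBS ether without the basicity that would isomerise the alkyne prematurely.

Step 13
Reactants: 19 α-alkynyl epoxy ketone (two molecules per molecule of product)
Product: 21 CNP0235815.2 (target), via vinylallenyl ketone 20 (not isolated)
Conditions: Et3N (20 mol%), toluene (1 M), 23 → 40 °C
Reagents that add atoms: a second molecule of 19 (isomerised in the same flask to 20; it supplies the other half of the dimer), CC(C)=CC[C@]12O[C@H]1[C@@H](O)C[C@H](C#CC(C)=C)C2=O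
Why: Catalytic amine should convert each molecule of the α-alkynyl ketone into the conjugated vinylallenyl ketone 20 (propargyl–allenyl prototropy), and two molecules of 20 should then combine in a thermal Diels–Alder homodimerisation (vinylallene of one as diene, allenone C6=C bond of the other as dienophile, the two allene sp carbons joining and the diene CH2 terminus bonding to C6), in which approach anti to the C2 prenyl group and on the hydrogen side of the allene terminus sets the spiro centre and the geometry of the dienyl alkene, the amine-labile allene axis lets the matched axial isomer react, and bonding of the diene in the enone plane on the carbonyl side fixes the second exocyclic alkene.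

**Compound list**
1 | 2-methylbut-1-en-3-yne | C=C(C)C#C | starting material
2 | (E)-3-(dimethylamino)prop-2-enal | CN(C)/C=C/C=O | starting material
3 | (E)-1-(dimethylamino)-6-methylhepta-1,6-dien-4-yn-3-ol (racemic; lithium alkoxide in the flask) | CN(C)/C=C/C(O)C#CC(C)=C | intermediate
4 | (E)-6-methylhepta-2,6-dien-4-ynal | C=C(C)C#C/C=C/C=O | intermediate
5 | cis-2-phenyl-1,3-dioxan-5-ol | O[C@H]1CO[C@@H](c2ccccc2)OC1 | starting material
6 | 2-phenyl-1,3-dioxan-5-one | O=C1COC(c2ccccc2)OC1 | intermediate
7 | 2-phenyl-5-(trimethylsilyloxy)-4H-1,3-dioxine (racemic) | C[Si](C)(C)OC1=COC(c2ccccc2)OC1 | intermediate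
8 | (3R)-6-methyl-3-(5-oxo-2-phenyl-1,3-dioxan-4-yl)hept-6-en-4-ynal (epimers at the dioxane carbons) | O=CC[C@H](C#CC(C)=C)C1OC(c2ccccc2)OCC1=O | intermediate
9 | (1S,3R,5R,6S,8R)-6-hydroxy-8-(3-methylbut-3-en-1-ynyl)-3-phenyl-2,4-dioxabicyclo[3.3.1]nonan-9-one (phenyl exo, hydroxyl axial, alkynyl equatorial) | O=C1[C@H]2O[C@@H](c3ccccc3)O[C@@H]1[C@@H](O)C[C@@H]2C#CC(C)=C | intermediate
10 | 6-O-tert-butyldimethylsilyl ether of 9 | O=C1[C@H]2O[C@@H](c3ccccc3)O[C@@H]1[C@@H](O[Si](C)(C)C(C)(C)C)C[C@@H]2C#CC(C)=C | intermediate
11 | 9-spiro-oxirane of 10 (oxirane O syn to the silyl ether, CH2 over the dioxane ring) | C1O[C@@]12[C@H]3O[C@@H](c4ccccc4)O[C@@H]2[C@@H](O[Si](C)(C)C(C)(C)C)C[C@@H]3C#CC(C)=C | intermediate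
12 | 9-hydroxy-9-(3-methylbut-2-enyl) benzylidene acetal (tertiary OH syn to the silyl ether) | CC(C)=CC[C@@]1(O)[C@H]2O[C@@H](c3ccccc3)O[C@@H]1[C@@H](O[Si](C)(C)C(C)(C)C)C[C@@H]2C#CC(C)=C | intermediate
13 | 4-(tert-butyldimethylsilyloxy)-2-(3-methylbut-2-enyl)-6-(3-methylbut-3-en-1-ynyl)cyclohexane-1,2,3-triol (O1, O3 cis; O2, O4 trans to them; alkynyl cis to O1) | CC(C)=CC[C@@]1(O)[C@@H](O)[C@@H](C#CC(C)=C)C[C@H](O[Si](C)(C)C(C)(C)C)[C@H]1O | intermediate
14 | 1-O-triethylsilyl ether of 13 | CC(C)=CC[C@@]1(O)[C@@H](O[Si](CC)(CC)CC)[C@@H](C#CC(C)=C)C[C@H](O[Si](C)(C)C(C)(C)C)[C@H]1O | intermediate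
15 | 3-O-methanesulfonate of 14 | CC(C)=CC[C@@]1(O)[C@@H](O[Si](CC)(CC)CC)[C@@H](C#CC(C)=C)C[C@H](O[Si](C)(C)C(C)(C)C)[C@H]1OS(C)(=O)=O | intermediate
16 | 2,3-epoxide (oxirane O cis to C4–OTBS, trans to prenyl) with C1–OTES | CC(C)=CC[C@]12O[C@H]1[C@@H](O[Si](C)(C)C(C)(C)C)C[C@H](C#CC(C)=C)[C@@H]2O[Si](CC)(CC)CC | intermediate
17 | epoxy alcohol (free C1–OH, C4–OTBS) | CC(C)=CC[C@]12O[C@H]1[C@@H](O[Si](C)(C)C(C)(C)C)C[C@H](C#CC(C)=C)[C@@H]2O | intermediate
18 | (1S,3R,5S,6S)-5-(tert-butyldimethylsilyloxy)-1-(3-methylbut-2-enyl)-3-(3-methylbut-3-en-1-ynyl)-7-oxabicyclo[4.1.0]heptan-2-one | CC(C)=CC[C@]12O[C@H]1[C@@H](O[Si](C)(C)C(C)(C)C)C[C@H](C#CC(C)=C)C2=O | intermediate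
19 | (1S,3R,5S,6S)-5-hydroxy-1-(3-methylbut-2-enyl)-3-(3-methylbut-3-en-1-ynyl)-7-oxabicyclo[4.1.0]heptan-2-one | CC(C)=CC[C@]12O[C@H]1[C@@H](O)C[C@H](C#CC(C)=C)C2=O | intermediate
20 | (1S,5S,6S)-5-hydroxy-3-(3-methylbuta-1,3-dienylidene)-1-(3-methylbut-2-enyl)-7-oxabicyclo[4.1.0]heptan-2-one (allene axis labile) | CC(C)=CC[C@]12O[C@H]1[C@@H](O)CC(=C=CC(C)=C)C2=O | intermediate
21 | CNP0235815.2 | C=C(C)/C=C1/C(=C2/C[C@H](O)[C@@H]3O[C@]3(CC=C(C)C)C2=O)C=C(C)C[C@@]12C[C@H](O)[C@@H]1O[C@]1(CC=C(C)C)C2=O | target

**Step count and risks**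

Total step count: 13. Longest linear sequence: 12 steps (5 → 21, steps 2 to 13).

Most likely to fail, riskiest first:

Step 4. The silyl enol ether may add 1,2 or 1,6 to the enynal iminium ion. The relay from C6 to C1/C3 may stay incomplete if enolisation at C1 and retro-aldol equilibration are slow, leaving much of the antipodal-series bicycle. Retro-Michael reaction may erode the C6 configuration, and the aldol may settle with the hydroxyl equatorial. The fallback sets out from 6: condensation with pyrrolidine gives the enamine 1-(2-phenyl-4H-1,3-dioxin-5-yl)pyrrolidine F1. Its Michael addition to 4 in MeCN, then hydrolysis with aqueous AcOH and aldol closure under pyrrolidinium acetate, should give the racemic bicyclic aldol, that is 9 together with its mirror image ent-9 F2. Lipase-catalysed transesterification with vinyl acetate (Candida antarctica lipase B, the enzyme and enantiomer pairing to be found by screening) should acetylate ent-9 to the acetate of ent-9 F3, which is separated. The fallback comes back to the route at 9.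

Step 13. The dimerisation may lose periselectivity (hetero-[4+2] through the enone oxygen, [2+2] at the allenes), take the wrong regio- or facial course, or be overtaken by conjugate addition of the free hydroxyl or the amine to the allenone and by oligomerisation. The fallback sets out from 18 and moves the cycloaddition in front of the desilylation: Et3N isomerisation gives the silyl-protected vinylallenyl ketone F4 (not isolated), two molecules of which should dimerise to the bis-TBS ether of the target F5. HF·pyridine then removes both silyl groups, and the fallback comes back to the route at 21.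

Step 8. Silylation may discriminate poorly between the two secondary hydroxyls or prefer the C3 hydroxyl, because the ring can populate a conformer in which the C4 silyl ether points away from C3–OH. The fallback sets out from 13 and makes the regioisomer productive by a protecting-group relay instead of relying on the sense of the selectivity. The 3-O-triethylsilyl ether of 13 F6 is acetylated at the remaining secondary hydroxyl (Ac2O, pyridine, DMAP, CH2Cl2) to the 1-O-acetyl-3-O-triethylsilyl derivative of 13 F7. PPTS in MeOH removes the TES group to give the 1-O-acetyl diol F8, and MsCl with Et3N gives its 3-O-methanesulfonate F9. K2CO3 in MeOH then cleaves the acetate and closes the epoxide through the C2 alkoxide; the freed C1 alkoxide is cis to the leaving group and cannot displace it. The fallback comes back to the route at 17.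

Further compounds
F1 | step 4 | 1-(2-phenyl-4H-1,3-dioxin-5-yl)pyrrolidine | C1=C(N2CCCC2)COC(c2ccccc2)O1
F2 | step 4 | ent-9, (1R,3S,5S,6R,8S)-6-hydroxy-8-(3-methylbut-3-en-1-ynyl)-3-phenyl-2,4-dioxabicyclo[3.3.1]nonan-9-one | O=C1[C@@H]2O[C@H](c3ccccc3)O[C@H]1[C@H](O)C[C@H]2C#CC(C)=C
F3 | step 4 | acetate of ent-9 | O=C1[C@@H]2O[C@H](c3ccccc3)O[C@H]1[C@H](OC(C)=O)C[C@H]2C#CC(C)=C
F4 | step 13 | (1S,5S,6S)-5-(tert-butyldimethylsilyloxy)-3-(3-methylbuta-1,3-dienylidene)-1-(3-methylbut-2-enyl)-7-oxabicyclo[4.1.0]heptan-2-one | CC(C)=CC[C@]12O[C@H]1[C@@H](O[Si](C)(C)C(C)(C)C)CC(=C=CC(C)=C)C2=O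
F5 | step 13 | bis-O-tert-butyldimethylsilyl ether of 21 | C=C(C)/C=C1/C(=C2/C[C@H](O[Si](C)(C)C(C)(C)C)[C@@H]3O[C@]3(CC=C(C)C)C2=O)C=C(C)C[C@@]12C[C@H](O[Si](C)(C)C(C)(C)C)[C@@H]1O[C@]1(CC=C(C)C)C2=O
F6 | step 8 | 3-O-triethylsilyl ether of 13 | CC(C)=CC[C@@]1(O)[C@@H](O)[C@@H](C#CC(C)=C)C[C@H](O[Si](C)(C)C(C)(C)C)[C@H]1O[Si](CC)(CC)CC
F7 | step 8 | 1-O-acetyl-3-O-triethylsilyl derivative of 13 | CC(C)=CC[C@@]1(O)[C@@H](OC(C)=O)[C@@H](C#CC(C)=C)C[C@H](O[Si](C)(C)C(C)(C)C)[C@H]1O[Si](CC)(CC)CC
F8 | step 8 | 1-O-acetyl derivative of 13 (free C2 and C3 hydroxyls) | CC(C)=CC[C@@]1(O)[C@@H](OC(C)=O)[C@@H](C#CC(C)=C)C[C@H](O[Si](C)(C)C(C)(C)C)[C@H]1O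
F9 | step 8 | 3-O-methanesulfonate of the 1-O-acetyl derivative of 13 | CC(C)=CC[C@@]1(O)[C@@H](OC(C)=O)[C@@H](C#CC(C)=C)C[C@H](O[Si](C)(C)C(C)(C)C)[C@H]1OS(C)(=O)=O
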